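# Synthesis plan for 7-hydroxy-3-[3-hydroxy-4-methoxy-5-(3-methylbut-2-enyl)phenyl]-5-methoxychromen-4-one (28)

## The problem

The target 28 is an isoflavone: a chromen-4-one (rings A and C) carrying ring B at C3. It has no stereocentre, so no centre can control another, and every difficulty is one of regiochemistry and of telling similar oxygens apart. Ring A bears oxygen at C5 and C7 in the less convenient arrangement. The C5 oxygen, which as a free hydroxyl is hydrogen-bonded to the C4 carbonyl and is the least reactive phenol of the molecule, is the methylated one, while the acidic C7 hydroxyl is free. Ring B is a 1,3,4,5-tetrasubstituted benzene whose central methoxy group (C4') lies between a free hydroxyl (C3') and a prenyl group (C5'), a pattern that electrophilic substitution of a simple anisole does not give. The prenyl group is the fragile element: once it is present, hydrogenolysis, strong protic or Lewis acid and electrophilic halogen or oxidant are excluded, and the O1–C2 enol ether of the chromone opens in hot hydroxide. The feature that can be exploited is the unit O5–C5–C6–C7–O7 on a benzene ring fused through C4a–C8a to a γ-pyranone, with C5 peri to the C4 carbonyl. A resorcinol fused to an existing enone double bond is what a vinylketene and an oxygen-substituted alkyne assemble, the ketene carbon becoming C5–OH and the oxygen-bearing alkyne carbon becoming C7. Made this way, the two ring A oxygens are formed already different (free hydroxyl at C5, silyl ether at C7).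

## Retrosynthesis

**28 to 26.** Only heteroatom bonds are cut first: the two O–Si bonds of bis-silyl ether 27, then the O–CH3 bond at C5, which leads to phenol 26. Fluoride removes both silyl groups in one operation and leaves the prenyl alkene alone, which acid-labile or hydrogenolysable groups would not. Methylating O5 while O7 and O3' are silylated is the step that sets the oxygen pattern. The forward methylation must alkylate a chelated phenol without loosening the C7 silyl ether.

**26 to 18 and 21.** Ring A is removed by cutting C5–C6, C7–C8 and C4a–C5; C8 is traced to the diazo carbon of diazoketone 18, and C6 and C7 to siloxyalkyne 21. The neighbouring cuts through ring C (deoxybenzoin, chalcone, acylation and closure at O1) all need a pre-formed phloroglucinol ring with three oxygens already differentiated. Here ring C is the bought pyranone and ring A is grown on it, and the mechanism leaves O5 as a hydroxyl and O7 as a silyl ether. The precursor is simpler by one ring and three carbon–carbon bonds, and 21 is a two-carbon unit. The forward reaction must join ketene and alkyne in one orientation, use light that the pyranone does not absorb, and leave the prenyl group untouched.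

**18 to 15.** The diazoketone is taken back to carboxylic acid 16 (the C–C bond between the acyl carbon and the diazo carbon is cut) and the acid to its methyl ester 15. The ester is the robust form in which the pyranone is carried through the cross-coupling. The forward activation must avoid free HCl because of the prenyl group.

**15 to 14 and 10.** The bond between the pyranone and ring B (the future C3–C1' bond) is cut to enol triflate 14 and arylboronate 10. Coupling at this stage, before the diazo group exists, puts the biaryl bond on two simple, stable partners. The enolic hydroxyl of comenate sits on exactly the carbon that becomes C3, so no regiochemical question arises.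

**14 to 11.** Triflate 14 comes from methyl comenate 13, that from comenic acid 12, and 12 from kojic acid 11 by oxidation of the hydroxymethyl group. All six ring C atoms, the C4 carbonyl, the oxygen handle for the coupling and the carbon that turns into the ketene are present in a bulk chemical.

**10 to 1 and 2.** Boronate 10 is cut at C–B to bromide 9, at O–Si to phenol 8, at C–O to dibromide 5, and at the aryl–prenyl bond to 2,4,6-tribromoanisole 1 and prenyl bromide 2. The symmetrical tribromide already has the 1,3,4,5 pattern. Its two bromines ortho to the methoxy group exchange with lithium in preference to the para one, so they can be replaced one after the other (prenyl, then hydroxyl). The para bromine is kept for the boron.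

**21 to 19.** The O–Si bond of 21 is cut to lithium ethynolate 20, which is traced to ethyl dibromoacetate 19 by loss of ethoxide from the ester dianion.

## Roads not taken

**Alternative 1:** Ring C is cut at C3–C4 and O1–C8a. Forward, the morpholine enamine A3 of the ring B arylacetaldehyde is C-acylated by 2-fluoro-6-methoxy-4-(allyloxy)benzoyl chloride A2. Aqueous K2CO3 then frees the enolate of the β-ketoaldehyde, whose oxygen displaces the fluorine ortho to the ketone to give protected isoflavone A1. Removal of the allyl and MOM groups completes the synthesis.
- Merits: the chemistry is ionic and scalable, needs no light and no diazo compound, and each elementary step has close precedent. The ring A pattern is fixed by the arene that is bought or made.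
- Weak points: A2 is a 1,3,5-trisubstituted fluoroarene with three different heteroatom substituents and needs its own multistep preparation. A3 requires a one-carbon homologation of a ring B aldehyde. The end game needs two deprotection regimes, one of them acidic in the presence of the prenyl group.
- Comparison: the key step of this road is probably more certain than the benzannulation. The chosen plan sets against it that the ring A oxygens are differentiated by the ring-forming mechanism, not by selective substitution on a fluoroarene, and that one fluoride treatment frees both phenols.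

**Alternative 2:** Ring A is cut at C5–C6 and C4a–C8a on an open-chain ketone. Forward, methoxyalkynyl ketone A5 and 1-methoxy-1,3-bis(trimethylsilyloxy)butadiene A6 undergo a Diels–Alder reaction. Loss of methanol and of the silyl groups on work-up gives deoxybenzoin A4 with the C5 methoxy group already in place, a one-carbon insertion closes ring C, and the MOM group is removed.
- Merits: the C5 methyl ether comes from the dienophile, so no chelated phenol has to be alkylated. In this respect the road is better than the chosen plan, which needs step 13.
- Weak points: A5 is a push–pull alkyne whose methoxy donor lowers its dienophilicity, and its doubly activated methylene invites isomerisation to an allenyl ketone. Ring C still has to be closed afterwards, and the final deprotection is acidic.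
- Comparison: step count is similar. The chosen plan keeps ring C intact from kojic acid and uses an ynol ether as an electron-rich partner of an electrophilic ketene, a matched pairing, where this road asks an electron-rich diene to add to a deactivated dienophile.

**Alternative 3:** The C3–C1' bond arises by a 1,2-aryl shift. Forward, 2'-hydroxychalcone A8 is treated with Tl(NO3)3 in methanol and trimethyl orthoformate, ring B migrates to the α-carbon, and HCl closes O1–C2 and removes both MOM groups to give bromo-isoflavone A7. The prenyl group must then be attached at the bromide by cross-coupling.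
- Merits: this is the shortest way to the isoflavone skeleton, it follows the biosynthesis, the chalcone comes from a single aldol condensation, and the C5 methoxy group is bought with the acetophenone.
- Weak points: it uses a stoichiometric amount of a toxic trivalent thallium salt. The prenyl alkene cannot be present during the oxidation, hence the bromine placeholder. The migrating ring has its 4-methoxy group flanked by two ortho substituents and twisted out of conjugation, which lowers its migratory aptitude. The late prenyl coupling on a diphenol has to control attack at the α- against the γ-carbon of the prenyl metal.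
- Comparison: this road is shorter and better precedented for isoflavones in general. The chosen plan avoids thallium and carries the complete ring B, prenyl included, into a single early Suzuki coupling.

Key step: step 12

Assumption: ethynyl triisopropylsilyl ether 21 is not treated as a catalogue compound and is made in step 11; it is taken to tolerate short-path distillation and cold storage as its alkyl-substituted homologues do.

## Route

Step 1
Reactants: 1 2,4,6-tribromoanisole; 2 1-bromo-3-methylbut-2-ene
Product: 5 1,5-dibromo-2-methoxy-3-(3-methylbut-2-enyl)benzene, via 3,5-dibromo-2-methoxyphenyllithium 3 (not isolated), via 3,5-dibromo-2-methoxyphenylcopper 4 (not isolated)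
Conditions: n-BuLi (1.0 equiv), Et2O, −78 °C; CuBr·SMe2 (1.0 equiv), −78 → −40 °C; 2, −40 → 0 °C
Reagents that add atoms: none
Why: Bromine–lithium exchange occurs at a bromine ortho to the methoxy group, where the aryllithium is stabilised by coordination and induction, and one equivalent of n-BuLi limits it to one of the two equivalent positions; transmetalation to copper and SN2 allylation at the unhindered CH2 of prenyl bromide give the linear prenyl arene.

Step 2
Reactants: 5 1,5-dibromo-2-methoxy-3-(3-methylbut-2-enyl)benzene
Product: 8 5-bromo-2-methoxy-3-(3-methylbut-2-enyl)phenol, via aryllithium 6 (not isolated), via dimethyl arylboronate 7 (not isolated)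
Conditions: n-BuLi, Et2O, −78 °C; B(OMe)3, −78 °C → rt; H2O2, aq. NaOH, 0 °C
Reagents that add atoms: hydrogen peroxide, OO
Why: A second ortho-directed bromine–lithium exchange, borylation and oxidation of the C–B bond (1,2-shift of aryl from boron to oxygen) convert the remaining ortho bromine into hydroxyl; the para bromine is kept and alkaline peroxide does not touch the isolated alkene.

Step 3
Reactants: 8 5-bromo-2-methoxy-3-(3-methylbut-2-enyl)phenol
Product: 9 [5-bromo-2-methoxy-3-(3-methylbut-2-enyl)phenoxy]triisopropylsilane
Conditions: TIPSCl, imidazole, DMF, rt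
Reagents that add atoms: triisopropylsilyl chloride, CC(C)[Si](Cl)(C(C)C)C(C)C
Why: Standard silylation of a phenol; the bulky triisopropylsilyl ether is chosen because it must survive aqueous phosphate, cold hydroxide and carbonate later and fall with fluoride at the end.

Step 4
Reactants: 9 [5-bromo-2-methoxy-3-(3-methylbut-2-enyl)phenoxy]triisopropylsilane
Product: 10 2-[4-methoxy-3-(3-methylbut-2-enyl)-5-(triisopropylsilyloxy)phenyl]-4,4,5,5-tetramethyl-1,3,2-dioxaborolane
Conditions: B2pin2, PdCl2(dppf) (3 mol%), KOAc, dioxane, 85 °C
Reagents that add atoms: bis(pinacolato)diboron, CC1(C)OB(OC1(C)C)B1OC(C)(C)C(C)(C)O1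
Why: Miyaura borylation of an unhindered aryl bromide; acetate is too weak a base to trigger Suzuki homocoupling or to attack the silyl ether, and the prenyl alkene is inert to the catalyst.

Step 5
Reactants: 11 kojic acid (5-hydroxy-2-(hydroxymethyl)pyran-4-one)
Product: 12 comenic acid (5-hydroxy-4-oxopyran-2-carboxylic acid)
Conditions: O2 (1 atm), Pd/C, aq. NaOH (pH 10–11), 25 °C; then HCl
Reagents that add atoms: water, O
Why: Heterogeneous aerobic oxidation of the activated primary alcohol on palladium proceeds through the aldehyde hydrate to the carboxylate, with O2 as terminal oxidant; this is the established conversion of kojic acid into comenic acid, and the enolate of the ring hydroxyl is not oxidised.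

Step 6
Reactants: 12 comenic acid
Product: 13 methyl 5-hydroxy-4-oxopyran-2-carboxylate
Conditions: MeOH, H2SO4 (cat.), reflux
Reagents that add atoms: methanol, CO
Why: Fischer esterification; the enolic hydroxyl is not etherified under these conditions.

Step 7
Reactants: 13 methyl 5-hydroxy-4-oxopyran-2-carboxylate
Product: 14 methyl 4-oxo-5-(trifluoromethylsulfonyloxy)pyran-2-carboxylate
Conditions: Tf2O, pyridine, CH2Cl2, −20 → 0 °C
Reagents that add atoms: trifluoromethanesulfonic anhydride, O=S(=O)(OS(=O)(=O)C(F)(F)F)C(F)(F)F
Why: O-Sulfonylation of an acidic enol, as used for cross-coupling of kojic-acid-derived pyranones; the triflate is the only leaving group in the molecule.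

Step 8
Reactants: 14 methyl 4-oxo-5-(trifluoromethylsulfonyloxy)pyran-2-carboxylate; 10 arylboronate
Product: 15 methyl 5-[4-methoxy-3-(3-methylbut-2-enyl)-5-(triisopropylsilyloxy)phenyl]-4-oxopyran-2-carboxylate
Conditions: Pd(PPh3)4 (5 mol%), K3PO4, dioxane/H2O (10:1), 70 °C
Reagents that add atoms: none
Why: Suzuki–Miyaura coupling: zerovalent palladium inserts into the C–O bond of the electron-poor enol triflate, the phosphate-activated boronate transmetalates and reductive elimination forms the pyranone–aryl bond (later C3–C1'); a mild base and little water limit hydrolysis of triflate and ester.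

Step 9
Reactants: 15 methyl ester
Product: 16 5-[4-methoxy-3-(3-methylbut-2-enyl)-5-(triisopropylsilyloxy)phenyl]-4-oxopyran-2-carboxylic acid
Conditions: LiOH (1.2 equiv), THF/H2O, 0 °C; then 1 M HCl to pH 3
Reagents that add atoms: lithium hydroxide, [Li+].[OH-]
Why: Saponification of an ester activated by the electron-poor ring is fast at 0 °C, so hydroxide has little time to add to C6 of the pyranone, and the hindered aryl silyl ether is not cleaved in the cold.

Step 10
Reactants: 16 carboxylic acid
Product: 18 2-(2-diazoacetyl)-5-[4-methoxy-3-(3-methylbut-2-enyl)-5-(triisopropylsilyloxy)phenyl]pyran-4-one, via isobutyl carbonic anhydride 17 (not isolated)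
Conditions: i-BuOCOCl, N-methylmorpholine, THF, −15 °C; CH2N2 (2.5 equiv), Et2O, 0 °C
Reagents that add atoms: diazomethane, C=[N+]=[N-]
Why: Acylation of diazomethane by a mixed carbonic anhydride (first stage of the Arndt–Eistert sequence); diazomethane attacks the more electrophilic pyranone acyl carbon, and no HCl is generated that could add to the prenyl alkene.

Step 11
Reactants: 19 ethyl dibromoacetate
Product: 21 ethynyl triisopropylsilyl ether, via lithium ethynolate 20 (not isolated)
Conditions: t-BuLi (4 equiv), THF, −78 → 0 °C; TIPSOTf, −78 °C → rt
Reagents that add atoms: triisopropylsilyl trifluoromethanesulfonate, CC(C)[Si](OS(=O)(=O)C(F)(F)F)(C(C)C)C(C)C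
Why: Twofold bromine–lithium exchange converts the dibromo ester through the α-bromo enolate into the ester dianion, which expels lithium ethoxide to give ynolate 20 (ynolate synthesis from α,α-dibromo esters); the bulky silyl triflate then silylates at oxygen, as in the known preparation of triisopropylsiloxyalkynes.

Step 12
Reactants: 18 diazoketone; 21 ethynyl triisopropylsilyl ether
Product: 26 5-hydroxy-3-[4-methoxy-3-(3-methylbut-2-enyl)-5-(triisopropylsilyloxy)phenyl]-7-(triisopropylsilyloxy)chromen-4-one, via pyranylketene 22 (not isolated), via siloxycyclobutenone 23 (not isolated), via dienylketene 24 (not isolated), via 4a-H dienone tautomer 25 (not isolated)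
Conditions: 21 (2.5 equiv), hν (365 nm), ClCH2CH2Cl, 25 °C; then 80 °C
Reagents that add atoms: none
Why: Excitation of the diazoketone expels N2 with 1,2-shift of the pyranyl group (Wolff rearrangement) to ketene 22, whose electrophilic carbonyl carbon is attacked by the unsubstituted, nucleophilic carbon of 21, and the [2+2] adduct is cyclobutenone 23 (new bonds C5–C6 and C7–C8). Light or gentle heat opens 23 in a four-electron conrotatory electrocyclic reaction to dienylketene 24; this opening is reversible, so material in which the pyranyl group has turned away from the ketene returns to 23 until it leaves through the productive geometry. Ring A is closed by a thermal six-electron disrotatory electrocyclisation in which the ketene carbon bonds to C4a of the pyranone (C4a–C5), and dienone 25 enolises to the hydrogen-bonded phenol 26. The closest known reaction type is the Danheiser benzannulation of alkenyl and heteroaryl diazoketones with trialkylsiloxyalkynes, which gives resorcinol monosilyl ethers of this kind; the pyranone double bond is less aromatic than the arenes used there and should take part at least as readily. No stereocentre is created; the sp3 centres of 23 and 25 are transient and racemic. The selectivity needed is regiochemical and comes from the polarisation of both partners: oxygen donation makes the CH terminus of 21 the nucleophile and the ketene C=O carbon is the electrophile, so the silyloxy group ends at C7 and the ketene oxygen at C5, peri to C4=O. Irradiation at 365 nm addresses the diazoketone band and not the pyranone absorption at shorter wavelength; product 26 can shed absorbed light through its chelated hydroxyl, which also makes it a poor trap for ketene 22. The isolated prenyl alkene is far less ketenophilic than the electron-rich alkyne, which is present in excess.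

Step 13
Reactants: 26 5-hydroxy bis-silyl ether
Product: 27 5-methoxy-3-[4-methoxy-3-(3-methylbut-2-enyl)-5-(triisopropylsilyloxy)phenyl]-7-(triisopropylsilyloxy)chromen-4-one
Conditions: MeI, K2CO3, acetone, 50 °C
Reagents that add atoms: iodomethane, CI
Why: Williamson methylation of the only free hydroxyl; dry acetone with sparingly soluble carbonate is the classical medium for chelated 5-hydroxyls and offers no nucleophile able to attack the hindered silicon atoms.

Step 14
Reactants: 27 5-methoxy bis-silyl ether
Product: 28 7-hydroxy-3-[3-hydroxy-4-methoxy-5-(3-methylbut-2-enyl)phenyl]-5-methoxychromen-4-one (target)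
Conditions: Bu4NF, AcOH, THF, 0 °C
Reagents that add atoms: none
Why: Fluoride cleaves both aryl silyl ethers through pentacoordinate silicon; acetic acid buffers the phenoxides, and alkene, methyl ethers and chromone are inert.

## Compound list

1 | 2,4,6-tribromoanisole | COc1c(Br)cc(Br)cc1Br | starting material
2 | 1-bromo-3-methylbut-2-ene | CC(C)=CCBr | starting material
3 | 3,5-dibromo-2-methoxyphenyllithium | COc1c([Li])cc(Br)cc1Br | intermediate
4 | 3,5-dibromo-2-methoxyphenylcopper | COc1c([Cu])cc(Br)cc1Br | intermediate
5 | 1,5-dibromo-2-methoxy-3-(3-methylbut-2-enyl)benzene | COc1c(Br)cc(Br)cc1CC=C(C)C | intermediate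
6 | 5-bromo-2-methoxy-3-(3-methylbut-2-enyl)phenyllithium | COc1c([Li])cc(Br)cc1CC=C(C)C | intermediate
7 | dimethyl [5-bromo-2-methoxy-3-(3-methylbut-2-enyl)phenyl]boronate | COB(OC)c1cc(Br)cc(CC=C(C)C)c1OC | intermediate
8 | 5-bromo-2-methoxy-3-(3-methylbut-2-enyl)phenol | COc1c(O)cc(Br)cc1CC=C(C)C | intermediate
9 | [5-bromo-2-methoxy-3-(3-methylbut-2-enyl)phenoxy]triisopropylsilane | COc1c(O[Si](C(C)C)(C(C)C)C(C)C)cc(Br)cc1CC=C(C)C | intermediate
10 | 2-[4-methoxy-3-(3-methylbut-2-enyl)-5-(triisopropylsilyloxy)phenyl]-4,4,5,5-tetramethyl-1,3,2-dioxaborolane | COc1c(O[Si](C(C)C)(C(C)C)C(C)C)cc(B2OC(C)(C)C(C)(C)O2)cc1CC=C(C)C | intermediate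
11 | kojic acid | OCc1cc(=O)c(O)co1 | starting material
12 | comenic acid | O=C(O)c1cc(=O)c(O)co1 | intermediate
13 | methyl 5-hydroxy-4-oxopyran-2-carboxylate | COC(=O)c1cc(=O)c(O)co1 | intermediate
14 | methyl 4-oxo-5-(trifluoromethylsulfonyloxy)pyran-2-carboxylate | COC(=O)c1cc(=O)c(OS(=O)(=O)C(F)(F)F)co1 | intermediate
15 | methyl 5-[4-methoxy-3-(3-methylbut-2-enyl)-5-(triisopropylsilyloxy)phenyl]-4-oxopyran-2-carboxylate | COC(=O)c1cc(=O)c(-c2cc(O[Si](C(C)C)(C(C)C)C(C)C)c(OC)c(CC=C(C)C)c2)co1 | intermediate
16 | 5-[4-methoxy-3-(3-methylbut-2-enyl)-5-(triisopropylsilyloxy)phenyl]-4-oxopyran-2-carboxylic acid | O=C(O)c1cc(=O)c(-c2cc(O[Si](C(C)C)(C(C)C)C(C)C)c(OC)c(CC=C(C)C)c2)co1 | intermediate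
17 | isobutyl carbonic anhydride of acid 16 | CC(C)COC(=O)OC(=O)c1cc(=O)c(-c2cc(O[Si](C(C)C)(C(C)C)C(C)C)c(OC)c(CC=C(C)C)c2)co1 | intermediate
18 | 2-(2-diazoacetyl)-5-[4-methoxy-3-(3-methylbut-2-enyl)-5-(triisopropylsilyloxy)phenyl]pyran-4-one | [N-]=[N+]=CC(=O)c1cc(=O)c(-c2cc(O[Si](C(C)C)(C(C)C)C(C)C)c(OC)c(CC=C(C)C)c2)co1 | intermediate
19 | ethyl dibromoacetate | CCOC(=O)C(Br)Br | starting material
20 | lithium ethynolate | [Li+].[O-]C#C | intermediate
21 | ethynyl triisopropylsilyl ether | C#CO[Si](C(C)C)(C(C)C)C(C)C | intermediate
22 | 2-(2-oxoethenyl)-5-arylpyran-4-one (pyranylketene) | O=C=Cc1cc(=O)c(-c2cc(O[Si](C(C)C)(C(C)C)C(C)C)c(OC)c(CC=C(C)C)c2)co1 | intermediate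
23 | 4-(5-aryl-4-oxopyran-2-yl)-3-(triisopropylsilyloxy)cyclobut-2-en-1-one (racemic) | O=C1C=C(O[Si](C(C)C)(C(C)C)C(C)C)C1c1cc(=O)c(-c2cc(O[Si](C(C)C)(C(C)C)C(C)C)c(OC)c(CC=C(C)C)c2)co1 | intermediate
24 | 4-(5-aryl-4-oxopyran-2-yl)-3-(triisopropylsilyloxy)buta-1,3-dien-1-one, pyranyl cis to the ketene arm | O=C=C/C(O[Si](C(C)C)(C(C)C)C(C)C)=C\c1cc(=O)c(-c2cc(O[Si](C(C)C)(C(C)C)C(C)C)c(OC)c(CC=C(C)C)c2)co1 | intermediate
25 | 3-aryl-7-(triisopropylsilyloxy)-4aH-chromene-4,5-dione (racemic keto tautomer of 26) | O=C1C=C(O[Si](C(C)C)(C(C)C)C(C)C)C=C2OC=C(-c3cc(O[Si](C(C)C)(C(C)C)C(C)C)c(OC)c(CC=C(C)C)c3)C(=O)C12 | intermediate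
26 | 5-hydroxy-3-[4-methoxy-3-(3-methylbut-2-enyl)-5-(triisopropylsilyloxy)phenyl]-7-(triisopropylsilyloxy)chromen-4-one | CC(C)[Si](Oc1cc(O)c2c(c1)occ(-c1cc(O[Si](C(C)C)(C(C)C)C(C)C)c(OC)c(CC=C(C)C)c1)c2=O)(C(C)C)C(C)C | intermediate
27 | 5-methoxy-3-[4-methoxy-3-(3-methylbut-2-enyl)-5-(triisopropylsilyloxy)phenyl]-7-(triisopropylsilyloxy)chromen-4-one | COc1cc(O[Si](C(C)C)(C(C)C)C(C)C)cc2occ(-c3cc(O[Si](C(C)C)(C(C)C)C(C)C)c(OC)c(CC=C(C)C)c3)c(=O)c12 | intermediate
28 | 7-hydroxy-3-[3-hydroxy-4-methoxy-5-(3-methylbut-2-enyl)phenyl]-5-methoxychromen-4-one | COc1c(O)cc(-c2coc3cc(O)cc(OC)c3c2=O)cc1CC=C(C)C | target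

## Step count and risk

Total: 14 steps. Longest linear sequence: 10 steps (steps 1–4, 8–10, 12–14).

**Step 12 (key step).** Three things are most likely to go wrong:
- competing light absorption by the aryl-pyranone chromophore, leading to photodegradation or incomplete Wolff rearrangement;
- diversion of ketene 22 (dimerisation, or slow cycloaddition if the siloxyalkyne rearranges or hydrolyses during the run);
- failure of dienylketene 24 to close onto the pyranone double bond, so that material stays at cyclobutenone 23 or decomposes on heating.

These risks exist because the pyranone has not been the alkene component of this annulation before and because the unsubstituted siloxyalkyne is the least robust member of its family.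

Fallback: ring A is bought instead of built, and the isoflavone is made by cross-coupling on a preformed chromone. The fallback sets out from boronate 10 and 1-(2,4-dihydroxy-6-methoxyphenyl)ethanone F1. The free, non-chelated hydroxyl is silylated (TIPSCl, imidazole) to 1-[2-hydroxy-6-methoxy-4-(triisopropylsilyloxy)phenyl]ethanone F2. Condensation with DMF dimethyl acetal gives enaminone F3, and iodine cyclises it to 3-iodo-5-methoxy-7-(triisopropylsilyloxy)chromen-4-one F4. Suzuki coupling of F4 with 10 (PdCl2(dppf), K3PO4) returns to the route at 27.

**Step 11.** The risks are deprotonation of 19 in competition with bromine–lithium exchange, which leads to brominated ynolates, and silylation of the unhindered ynolate at carbon to a silylketene. Loss of the small, hydrolytically sensitive product on isolation is a further risk. The parent ynolate lacks the substituent that shields carbon in the known cases.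

Fallback: the ynolate is generated by fragmentation of a heterocycle. 3-Phenylisoxazole F5 is lithiated at C5 with n-BuLi at −78 °C. The 5-lithio-3-phenylisoxazole F6 breaks up on warming into benzonitrile and lithium ethynolate 20, the point at which the route is rejoined; silylation as in step 11 gives 21.

**Step 10.** Diazomethane may undergo dipolar cycloaddition to the acyl-activated C2=C3 bond of the pyranone, or attack the carbonate carbonyl of 17 and return ester 15. The ring is an electron-poor alkene as well as an acyl donor.

Fallback: the diazo group is introduced by diazo transfer, without diazomethane, starting from 16. Amide formation with N,O-dimethylhydroxylamine gives Weinreb amide F7, and MeMgBr at −78 °C gives the 2-acetylpyranone F8. LiHMDS and 2,2,2-trifluoroethyl trifluoroacetate give trifluoroacetyl diketone F9. Methanesulfonyl azide with Et3N and water transfers the diazo group with loss of the trifluoroacetyl group and returns to 18.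

**Step 13.** The C7 silyl ether, whose phenoxide is a good leaving group because it is conjugated to the C4 carbonyl, may be lost under carbonate and the freed C7 oxygen methylated. The chelated hydroxyl may also react too slowly.

Fallback: protecting groups are exchanged before the methylation, starting from 26. Bu4NF gives triol F10, and MOMCl with i-Pr2NEt etherifies the two non-chelated hydroxyls to F11. The single chelated hydroxyl is then methylated under forcing conditions (MeI, K2CO3, DMF) to F12. HCl in MeOH at rt removes the MOM groups and gives 28 directly.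

**Step 1 (the same question returns in step 2).** Exchange may occur at the para bromine or twice, and the allylation may go through the γ-carbon to the 1,1-dimethylallyl isomer. Ortho preference rests on coordination, which is solvent dependent.

Fallback: the para position is left as C–H and borylated last, starting from 2 and 2,6-dibromoanisole F13. Monolithiation, copper transmetalation and prenylation give 1-bromo-2-methoxy-3-(3-methylbut-2-enyl)benzene F14. Lithiation, borylation and oxidation give 2-methoxy-3-(3-methylbut-2-enyl)phenol F15, and silylation gives F16. Sterically controlled C–H borylation with [Ir(OMe)(cod)]2, 4,4'-di-tert-butyl-2,2'-bipyridine and B2pin2 occurs at the only position without an ortho substituent (para to the methoxy group) and returns to 10.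

## Further compounds

F1 | step 12 | 1-(2,4-dihydroxy-6-methoxyphenyl)ethanone | CC(=O)c1c(O)cc(O)cc1OC
F2 | step 12 | 1-[2-hydroxy-6-methoxy-4-(triisopropylsilyloxy)phenyl]ethanone | CC(=O)c1c(O)cc(O[Si](C(C)C)(C(C)C)C(C)C)cc1OC
F3 | step 12 | (E)-3-(dimethylamino)-1-[2-hydroxy-6-methoxy-4-(triisopropylsilyloxy)phenyl]prop-2-en-1-one | CN(C)/C=C/C(=O)c1c(O)cc(O[Si](C(C)C)(C(C)C)C(C)C)cc1OC
F4 | step 12 | 3-iodo-5-methoxy-7-(triisopropylsilyloxy)chromen-4-one | COc1cc(O[Si](C(C)C)(C(C)C)C(C)C)cc2occ(I)c(=O)c12
F5 | step 11 | 3-phenylisoxazole | c1ccc(-c2ccon2)cc1
F6 | step 11 | 5-lithio-3-phenylisoxazole | [Li]c1cc(-c2ccccc2)no1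
F7 | step 10 | N-methoxy-N-methyl-5-[4-methoxy-3-(3-methylbut-2-enyl)-5-(triisopropylsilyloxy)phenyl]-4-oxopyran-2-carboxamide | CON(C)C(=O)c1cc(=O)c(-c2cc(O[Si](C(C)C)(C(C)C)C(C)C)c(OC)c(CC=C(C)C)c2)co1
F8 | step 10 | 2-acetyl-5-[4-methoxy-3-(3-methylbut-2-enyl)-5-(triisopropylsilyloxy)phenyl]pyran-4-one | CC(=O)c1cc(=O)c(-c2cc(O[Si](C(C)C)(C(C)C)C(C)C)c(OC)c(CC=C(C)C)c2)co1
F9 | step 10 | 4,4,4-trifluoro-1-[5-[4-methoxy-3-(3-methylbut-2-enyl)-5-(triisopropylsilyloxy)phenyl]-4-oxopyran-2-yl]butane-1,3-dione | O=C(CC(=O)C(F)(F)F)c1cc(=O)c(-c2cc(O[Si](C(C)C)(C(C)C)C(C)C)c(OC)c(CC=C(C)C)c2)co1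
F10 | step 13 | 5,7-dihydroxy-3-[3-hydroxy-4-methoxy-5-(3-methylbut-2-enyl)phenyl]chromen-4-one | COc1c(O)cc(-c2coc3cc(O)cc(O)c3c2=O)cc1CC=C(C)C
F11 | step 13 | 5-hydroxy-7-(methoxymethoxy)-3-[4-methoxy-3-(methoxymethoxy)-5-(3-methylbut-2-enyl)phenyl]chromen-4-one | COCOc1cc(O)c2c(c1)occ(-c1cc(OCOC)c(OC)c(CC=C(C)C)c1)c2=O
F12 | step 13 | 5-methoxy-7-(methoxymethoxy)-3-[4-methoxy-3-(methoxymethoxy)-5-(3-methylbut-2-enyl)phenyl]chromen-4-one | COCOc1cc(OC)c2c(c1)occ(-c1cc(OCOC)c(OC)c(CC=C(C)C)c1)c2=O
F13 | step 1 | 2,6-dibromoanisole | COc1c(Br)cccc1Br
F14 | step 1 | 1-bromo-2-methoxy-3-(3-methylbut-2-enyl)benzene | COc1c(Br)cccc1CC=C(C)C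
F15 | step 1 | 2-methoxy-3-(3-methylbut-2-enyl)phenol | COc1c(O)cccc1CC=C(C)C
F16 | step 1 | [2-methoxy-3-(3-methylbut-2-enyl)phenoxy]triisopropylsilane | COc1c(O[Si](C(C)C)(C(C)C)C(C)C)cccc1CC=C(C)C
A1 | alternative 1 | 7-(allyloxy)-5-methoxy-3-[4-methoxy-3-(methoxymethoxy)-5-(3-methylbut-2-enyl)phenyl]chromen-4-one | C=CCOc1cc(OC)c2c(c1)occ(-c1cc(OCOC)c(OC)c(CC=C(C)C)c1)c2=O
A2 | alternative 1 | 2-fluoro-6-methoxy-4-(allyloxy)benzoyl chloride | C=CCOc1cc(F)c(C(=O)Cl)c(OC)c1
A3 | alternative 1 | 4-[(E)-2-[4-methoxy-3-(methoxymethoxy)-5-(3-methylbut-2-enyl)phenyl]ethenyl]morpholine | COCOc1cc(/C=C/N2CCOCC2)cc(CC=C(C)C)c1OC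
A4 | alternative 2 | 1-(2,4-dihydroxy-6-methoxyphenyl)-2-[4-methoxy-3-(methoxymethoxy)-5-(3-methylbut-2-enyl)phenyl]ethanone | COc1cc(O)cc(O)c1C(=O)Cc1cc(OCOC)c(OC)c(CC=C(C)C)c1
A5 | alternative 2 | 4-methoxy-1-[4-methoxy-3-(methoxymethoxy)-5-(3-methylbut-2-enyl)phenyl]but-3-yn-2-one | COC#CC(=O)Cc1cc(OCOC)c(OC)c(CC=C(C)C)c1
A6 | alternative 2 | 1-methoxy-1,3-bis(trimethylsilyloxy)buta-1,3-diene | COC(O[Si](C)(C)C)=CC(=C)O[Si](C)(C)C
A7 | alternative 3 | 3-(3-bromo-5-hydroxy-4-methoxyphenyl)-7-hydroxy-5-methoxychromen-4-one | COc1cc(O)cc2occ(-c3cc(O)c(OC)c(Br)c3)c(=O)c12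
A8 | alternative 3 | (E)-3-[3-bromo-4-methoxy-5-(methoxymethoxy)phenyl]-1-[2-hydroxy-6-methoxy-4-(methoxymethoxy)phenyl]prop-2-en-1-one | COCOc1cc(O)c(C(=O)/C=C/c2cc(Br)c(OC)c(OCOC)c2)c(OC)c1
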